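The target is cut at its E‑disubstituted alkene into a vinylboronate carrying lactone ring A and oxolane ring B, and a butenolide (ring C) allyl bromide. Rings A and B are made together: the three C–O bonds at the quaternary C5 of ring A and at C2 and quaternary C5 of ring B form a 1,2,5 array that maps onto two E‑trisubstituted alkenes of an isoprenoid chain. Acid makes a bis‑epoxide zip up: the ester carbonyl oxygen closes ring A, the freed secondary hydroxyl closes ring B, and both quaternary centres are set by inversion. The precursor is a linear tert‑butyl ester with a (2S,3S)‑2,3‑epoxy alcohol and a (R,R)‑epoxide.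

Key step: step 8

Remarks on the chemistry:
- Ring A is the oxolan‑2‑one, ring B the oxolane, ring C the furan‑2(5H)‑one.
- A free γ,δ‑epoxy acid would lactonise as soon as it forms, and a free acid would bind the titanium tartrate catalyst. The carboxyl terminus is therefore carried as its tert‑butyl ester, whose carbonyl oxygen is the nucleophile of the key step and whose alkyl group leaves as 2‑methylpropene.
- The C12 chain is built from geraniol by allylic oxidation and ester‑enolate alkylation, which installs the ester directly.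
- Assumption: geraniol, furan‑2(5H)‑one, 5‑bromo‑2‑methylpent‑2‑ene and all named reagents (including Cl2CHBpin and the D‑fructose‑derived ketone) are taken as commercial.

**Step 1**
Reactants: 1 geraniol, (2E)‑3,7‑dimethylocta‑2,6‑dien‑1‑ol
Product: 2 tert‑butyl{[(2E)‑3,7‑dimethylocta‑2,6‑dien‑1‑yl]oxy}dimethylsilane
Conditions: t‑BuMe2SiCl, imidazole, DMF, 0 °C to rt
Reagents that add atoms: tert‑butyldimethylsilyl chloride, CC(C)(C)[Si](C)(C)Cl
Why: Imidazole‑mediated silylation (silyl ether protection) of the primary allylic alcohol leaves both alkenes untouched and creates no stereocentre.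

**Step 2**
Reactants: 2 tert‑butyl{[(2E)‑3,7‑dimethylocta‑2,6‑dien‑1‑yl]oxy}dimethylsilane
Product: 3 (2E,6E)‑8‑{[tert‑butyl(dimethyl)silyl]oxy}‑2,6‑dimethylocta‑2,6‑dien‑1‑ol
Conditions: SeO2 (0.3 equiv), salicylic acid (0.1 equiv), t‑BuOOH (70% aq.), CH2Cl2, rt
Reagents that add atoms: selenium dioxide, O=[Se]=O (oxygen carrier); tert‑butyl hydroperoxide, CC(C)(C)OO (terminal oxidant)
Why: Riley‑type allylic oxidation (ene reaction, then [2,3]‑sigmatropic shift) should attack the more electron‑rich terminal trisubstituted alkene at the methyl trans to the chain and give the E‑allylic alcohol; the silyloxy‑bearing alkene is less nucleophilic, and the reaction is stopped before over‑oxidation to the enal.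

**Step 3**
Reactants: 3 (2E,6E)‑8‑{[tert‑butyl(dimethyl)silyl]oxy}‑2,6‑dimethylocta‑2,6‑dien‑1‑ol
Product: 4 {[(2E,6E)‑8‑bromo‑3,7‑dimethylocta‑2,6‑dien‑1‑yl]oxy}(tert‑butyl)dimethylsilane
Conditions: CBr4, PPh3, CH2Cl2, −20 to 0 °C
Reagents that add atoms: carbon tetrabromide, BrC(Br)(Br)Br
Why: Appel bromination displaces the alkoxyphosphonium ion of the primary allylic alcohol by SN2 under neutral conditions, so the silyl ether and both alkene geometries should be kept.

**Step 4**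
Reactants: 4 {[(2E,6E)‑8‑bromo‑3,7‑dimethylocta‑2,6‑dien‑1‑yl]oxy}(tert‑butyl)dimethylsilane
Product: 5 tert‑butyl (4E,8E)‑10‑{[tert‑butyl(dimethyl)silyl]oxy}‑4,8‑dimethyldeca‑4,8‑dienoate
Conditions: LiN(iPr)2, t‑BuOAc, THF, −78 °C; then 4, DMPU, −78 to 0 °C
Reagents that add atoms: tert‑butyl acetate, CC(=O)OC(C)(C)C
Why: SN2 alkylation of the lithium enolate of tert‑butyl acetate by the primary allylic bromide adds the two‑carbon ester terminus at the right oxidation level; excess enolate suppresses dialkylation and no stereocentre is formed.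

**Step 5**
Reactants: 5 tert‑butyl (4E,8E)‑10‑{[tert‑butyl(dimethyl)silyl]oxy}‑4,8‑dimethyldeca‑4,8‑dienoate
Product: 6 tert‑butyl (4E,8E)‑10‑hydroxy‑4,8‑dimethyldeca‑4,8‑dienoate
Conditions: Bu4NF, THF, 0 °C to rt
Reagents that add atoms: none
Why: Fluoride‑induced desilylation frees the allylic alcohol needed to direct the titanium epoxidation, and the tert‑butyl ester is stable to Bu4NF.

**Step 6**
Reactants: 6 tert‑butyl (4E,8E)‑10‑hydroxy‑4,8‑dimethyldeca‑4,8‑dienoate
Product: 7 tert‑butyl (4E)‑6‑[(2S,3S)‑3‑(hydroxymethyl)‑2‑methyloxiran‑2‑yl]‑4‑methylhex‑4‑enoate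
Conditions: Ti(OiPr)4 (10 mol %), L‑(+)‑diethyl tartrate (12 mol %), t‑BuOOH (in isooctane), 4 Å MS, CH2Cl2, −20 °C
Reagents that add atoms: tert‑butyl hydroperoxide, CC(C)(C)OO
Why: Katsuki–Sharpless asymmetric epoxidation is directed by the allylic hydroxyl, so only the 8,9‑alkene reacts, and the L‑(+)‑tartrate titanium complex should deliver oxygen to the face that gives the (2S,3S)‑epoxy alcohol, as it does with geraniol and other E‑3‑methylalk‑2‑en‑1‑ols.

**Step 7**
Reactants: 7 tert‑butyl (4E)‑6‑[(2S,3S)‑3‑(hydroxymethyl)‑2‑methyloxiran‑2‑yl]‑4‑methylhex‑4‑enoate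
Product: 8 tert‑butyl 3‑[(2R,3R)‑3‑{2‑[(2S,3S)‑3‑(hydroxymethyl)‑2‑methyloxiran‑2‑yl]ethyl}‑2‑methyloxiran‑2‑yl]propanoate
Conditions: D‑fructose‑derived Shi ketone (1,2:4,5‑di‑O‑isopropylidene‑β‑D‑erythro‑2,3‑hexodiulo‑2,6‑pyranose, 0.3 equiv), Oxone (KHSO5), K2CO3, Bu4NHSO4, MeCN/CH2(OMe)2, aq. Na2B4O7/Na2EDTA buffer (pH 10.5), 0 °C
Reagents that add atoms: potassium peroxymonosulfate (active component of Oxone), [K+].[O-]S(=O)(=O)OO
Why: Shi epoxidation by the chiral dioxirane of the D‑fructose‑derived ketone should convert the remaining E‑trisubstituted alkene into the (R,R)‑epoxide through the spiro transition state under reagent control; 2,3‑epoxy alcohols and tert‑butyl esters persist in this cold basic buffer, which also prevents premature acid‑triggered cyclisation.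

**Step 8**
Reactants: 8 tert‑butyl 3‑[(2R,3R)‑3‑{2‑[(2S,3S)‑3‑(hydroxymethyl)‑2‑methyloxiran‑2‑yl]ethyl}‑2‑methyloxiran‑2‑yl]propanoate
Product: 10 (5S)‑5‑[(2R,5R)‑5‑[(1S)‑1,2‑dihydroxyethyl]‑5‑methyloxolan‑2‑yl]‑5‑methyloxolan‑2‑one, via hydroxy‑lactone epoxy alcohol 9 (not isolated)
Conditions: (1S)‑(+)‑10‑camphorsulfonic acid (CSA, 0.2 equiv), CH2Cl2, 0 °C to rt
Reagents that add atoms: none
Why: Protonation activates the epoxides; the tert‑butyl ester carbonyl oxygen attacks the tertiary carbon of the γ,δ‑epoxy ester from the rear (5‑exo‑tet) and the alkoxycarbenium ion sheds 2‑methylpropene, giving lactone ring A and the free secondary hydroxyl of 9, which then attacks the tertiary carbon of the protonated 2,3‑epoxy alcohol (5‑exo‑tet) to close oxolane ring B. The closest known reaction types are exo‑selective acid‑mediated polyepoxide cascades terminated by tert‑butyl esters or carbonates, and the opening of 2,3‑epoxy alcohols at the distal tertiary carbon by a tethered hydroxyl. Both new quaternary stereocentres arise by inversion: the (R)‑configured tertiary epoxide carbon from the Shi step becomes the (S)‑C5 of ring A, and the (S)‑configured one from the Sharpless step becomes the (R)‑C5 of ring B, while the two CH–O centres keep their epoxide oxygens and configurations. The step needs exo rather than endo opening at both epoxides and ester participation ahead of epoxide–epoxide cross‑talk; each attacked carbon is tertiary and proximal to its nucleophile, so ring size and cation stability point the same way, the hydroxymethyl group inductively deactivates the neighbouring secondary carbon, and the ester carbonyl sits in a five‑membered relationship to its epoxide. If the 2,3‑epoxide is activated first, attack by the other epoxide oxygen and capture of the epoxonium ion at its tertiary carbon by the ester lead to the same product with the same inversions.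

**Step 9**
Reactants: 10 (5S)‑5‑[(2R,5R)‑5‑[(1S)‑1,2‑dihydroxyethyl]‑5‑methyloxolan‑2‑yl]‑5‑methyloxolan‑2‑one
Product: 11 (2R,5R)‑2‑methyl‑5‑[(2S)‑2‑methyl‑5‑oxooxolan‑2‑yl]oxolane‑2‑carbaldehyde
Conditions: NaIO4, THF/H2O, 0 °C to rt
Reagents that add atoms: none
Why: Periodate glycol cleavage (Malaprade reaction) removes the terminal carbinol carbon as formaldehyde and leaves the aldehyde on the quaternary oxolane carbon, which has no α‑hydrogen and so cannot epimerise.

**Step 10**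
Reactants: 11 (2R,5R)‑2‑methyl‑5‑[(2S)‑2‑methyl‑5‑oxooxolan‑2‑yl]oxolane‑2‑carbaldehyde
Product: 12 (5S)‑5‑methyl‑5‑{(2R,5R)‑5‑methyl‑5‑[(E)‑2‑(4,4,5,5‑tetramethyl‑1,3,2‑dioxaborolan‑2‑yl)ethenyl]oxolan‑2‑yl}oxolan‑2‑one
Conditions: CrCl2 (8 equiv), Cl2CHBpin (2 equiv), LiI (4 equiv), THF, rt
Reagents that add atoms: 2‑(dichloromethyl)‑4,4,5,5‑tetramethyl‑1,3,2‑dioxaborolane, ClC(Cl)B1OC(C)(C)C(C)(C)O1
Why: Takai–Utimoto olefination: the geminal dichromium reagent formed from the boryl dihalide (after iodide exchange) and divalent chromium chloride adds to the aldehyde and eliminates to give the E‑alkenylboronate, and CrCl2 tolerates the lactone.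

**Step 11**
Reactants: 13 furan‑2(5H)‑one
Product: 15 3‑bromofuran‑2(5H)‑one, via trans‑3,4‑dibromooxolan‑2‑one 14 (not isolated)
Conditions: Br2, CH2Cl2, 0 °C to rt; then Et3N, 0 °C
Reagents that add atoms: bromine, BrBr
Why: Anti addition of bromine to the butenolide alkene, then E1cB dehydrobromination by Et3N (loss of the acidic α‑hydrogen and the β‑bromide), should return the conjugated lactone with bromine at C3.

**Step 12**
Reactants: 15 3‑bromofuran‑2(5H)‑one; 16 5‑bromo‑2‑methylpent‑2‑ene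
Product: 18 3‑(4‑methylpent‑3‑en‑1‑yl)furan‑2(5H)‑one, via (4‑methylpent‑3‑en‑1‑yl)zinc bromide 17 (not isolated)
Conditions: 16, Zn dust (activated with BrCH2CH2Br and Me3SiCl), LiCl, THF, 50 °C; then 15, PdCl2(dppf) (5 mol %), THF, rt
Reagents that add atoms: none
Why: Negishi coupling: LiCl‑promoted zinc insertion gives an alkylzinc halide too mild to add to or deprotonate the butenolide, and palladium with the wide‑bite‑angle dppf ligand should couple it with the α‑bromo enoate faster than β‑hydride elimination.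

**Step 13**
Reactants: 18 3‑(4‑methylpent‑3‑en‑1‑yl)furan‑2(5H)‑one
Product: 19 3‑[(3E)‑5‑hydroxy‑4‑methylpent‑3‑en‑1‑yl]furan‑2(5H)‑one
Conditions: SeO2 (0.3 equiv), salicylic acid (0.1 equiv), t‑BuOOH (70% aq.), CH2Cl2, rt
Reagents that add atoms: selenium dioxide, O=[Se]=O (oxygen carrier); tert‑butyl hydroperoxide, CC(C)(C)OO (terminal oxidant)
Why: Riley‑type allylic oxidation should take the methyl trans to the chain on the electron‑rich trisubstituted alkene and give the E‑allylic alcohol, while the electron‑poor butenolide alkene does not enter the ene reaction.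

**Step 14**
Reactants: 19 3‑[(3E)‑5‑hydroxy‑4‑methylpent‑3‑en‑1‑yl]furan‑2(5H)‑one
Product: 20 3‑[(3E)‑5‑bromo‑4‑methylpent‑3‑en‑1‑yl]furan‑2(5H)‑one
Conditions: CBr4, PPh3, CH2Cl2, 0 °C
Reagents that add atoms: carbon tetrabromide, BrC(Br)(Br)Br
Why: Appel bromination of the primary allylic alcohol proceeds by SN2 under neutral conditions that the butenolide tolerates, with the alkene geometry kept.

**Step 15**
Reactants: 12 (5S)‑5‑methyl‑5‑{(2R,5R)‑5‑methyl‑5‑[(E)‑2‑(4,4,5,5‑tetramethyl‑1,3,2‑dioxaborolan‑2‑yl)ethenyl]oxolan‑2‑yl}oxolan‑2‑one; 20 3‑[(3E)‑5‑bromo‑4‑methylpent‑3‑en‑1‑yl]furan‑2(5H)‑one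
Product: 21 (5S)‑5‑methyl‑5‑{(2R,5R)‑5‑methyl‑5‑[(1E,4E)‑4‑methyl‑7‑(2‑oxo‑2,5‑dihydrofuran‑3‑yl)hepta‑1,4‑dien‑1‑yl]oxolan‑2‑yl}oxolan‑2‑one (CNP0301418.1)
Conditions: PdCl2(dppf) (5 mol %), K3PO4 (aq.), THF, rt, degassed; 20 in slight excess
Reagents that add atoms: none
Why: Suzuki–Miyaura coupling of an alkenylboronate with an allylic bromide: oxidative addition gives a π‑allylpalladium complex, and transmetalation then reductive elimination at the less hindered CH2 terminus should give the linear 1,4‑diene with both E geometries kept (syn–anti isomerisation would need palladium σ‑bonded at the secondary allyl terminus); cold aqueous phosphate spares both lactones and no stereocentre is touched.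

**Compound list**
1 | geraniol, (2E)‑3,7‑dimethylocta‑2,6‑dien‑1‑ol | CC(C)=CCC/C(C)=C/CO | starting material
2 | tert‑butyl{[(2E)‑3,7‑dimethylocta‑2,6‑dien‑1‑yl]oxy}dimethylsilane | CC(C)=CCC/C(C)=C/CO[Si](C)(C)C(C)(C)C | intermediate
3 | (2E,6E)‑8‑{[tert‑butyl(dimethyl)silyl]oxy}‑2,6‑dimethylocta‑2,6‑dien‑1‑ol | OC/C(C)=C/CC/C(C)=C/CO[Si](C)(C)C(C)(C)C | intermediate
4 | {[(2E,6E)‑8‑bromo‑3,7‑dimethylocta‑2,6‑dien‑1‑yl]oxy}(tert‑butyl)dimethylsilane | BrC/C(C)=C/CC/C(C)=C/CO[Si](C)(C)C(C)(C)C | intermediate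
5 | tert‑butyl (4E,8E)‑10‑{[tert‑butyl(dimethyl)silyl]oxy}‑4,8‑dimethyldeca‑4,8‑dienoate | CC(C)(C)OC(=O)CC/C(C)=C/CC/C(C)=C/CO[Si](C)(C)C(C)(C)C | intermediate
6 | tert‑butyl (4E,8E)‑10‑hydroxy‑4,8‑dimethyldeca‑4,8‑dienoate | CC(C)(C)OC(=O)CC/C(C)=C/CC/C(C)=C/CO | intermediate
7 | tert‑butyl (4E)‑6‑[(2S,3S)‑3‑(hydroxymethyl)‑2‑methyloxiran‑2‑yl]‑4‑methylhex‑4‑enoate | OC[C@@H]1O[C@@]1(C)CC/C=C(\C)CCC(=O)OC(C)(C)C | intermediate
8 | tert‑butyl 3‑[(2R,3R)‑3‑{2‑[(2S,3S)‑3‑(hydroxymethyl)‑2‑methyloxiran‑2‑yl]ethyl}‑2‑methyloxiran‑2‑yl]propanoate (key‑step precursor) | OC[C@@H]1O[C@@]1(C)CC[C@H]2O[C@]2(C)CCC(=O)OC(C)(C)C | intermediate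
9 | (5S)‑5‑{(1R)‑1‑hydroxy‑3‑[(2S,3S)‑3‑(hydroxymethyl)‑2‑methyloxiran‑2‑yl]propyl}‑5‑methyloxolan‑2‑one | OC[C@@H]1O[C@@]1(C)CC[C@@H](O)[C@]2(C)CCC(=O)O2 | intermediate (not isolated)
10 | (5S)‑5‑[(2R,5R)‑5‑[(1S)‑1,2‑dihydroxyethyl]‑5‑methyloxolan‑2‑yl]‑5‑methyloxolan‑2‑one (key‑step product) | OC[C@H](O)[C@@]1(C)CC[C@H]([C@]2(C)CCC(=O)O2)O1 | intermediate
11 | (2R,5R)‑2‑methyl‑5‑[(2S)‑2‑methyl‑5‑oxooxolan‑2‑yl]oxolane‑2‑carbaldehyde | O=C[C@@]1(C)CC[C@H]([C@]2(C)CCC(=O)O2)O1 | intermediate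
12 | (5S)‑5‑methyl‑5‑{(2R,5R)‑5‑methyl‑5‑[(E)‑2‑(4,4,5,5‑tetramethyl‑1,3,2‑dioxaborolan‑2‑yl)ethenyl]oxolan‑2‑yl}oxolan‑2‑one | CC1(C)OB(/C=C/[C@@]2(C)CC[C@H]([C@]3(C)CCC(=O)O3)O2)OC1(C)C | intermediate
13 | furan‑2(5H)‑one | O=C1OCC=C1 | starting material
14 | trans‑3,4‑dibromooxolan‑2‑one (racemic; one enantiomer drawn) | O=C1OC[C@H](Br)[C@H]1Br | intermediate (not isolated)
15 | 3‑bromofuran‑2(5H)‑one | O=C1OCC=C1Br | intermediate
16 | 5‑bromo‑2‑methylpent‑2‑ene | CC(C)=CCCBr | starting material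
17 | (4‑methylpent‑3‑en‑1‑yl)zinc bromide | CC(C)=CCC[Zn]Br | intermediate (not isolated)
18 | 3‑(4‑methylpent‑3‑en‑1‑yl)furan‑2(5H)‑one | CC(C)=CCCC1=CCOC1=O | intermediate
19 | 3‑[(3E)‑5‑hydroxy‑4‑methylpent‑3‑en‑1‑yl]furan‑2(5H)‑one | OC/C(C)=C/CCC1=CCOC1=O | intermediate
20 | 3‑[(3E)‑5‑bromo‑4‑methylpent‑3‑en‑1‑yl]furan‑2(5H)‑one | BrC/C(C)=C/CCC1=CCOC1=O | intermediate
21 | (5S)‑5‑methyl‑5‑{(2R,5R)‑5‑methyl‑5‑[(1E,4E)‑4‑methyl‑7‑(2‑oxo‑2,5‑dihydrofuran‑3‑yl)hepta‑1,4‑dien‑1‑yl]oxolan‑2‑yl}oxolan‑2‑one | C/C(=C\CCC1=CCOC1=O)C/C=C/[C@@]1(C)CC[C@H]([C@]2(C)CCC(=O)O2)O1 | target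

**Step count**
Total: 15 steps. Longest linear sequence: 11 steps (steps 1–10 and 15); the side chain takes steps 11–14.

**Steps most likely to fail**

1. Step 8. The double ring closure may lose regiocontrol through cross‑talk between the two protonated epoxides (one epoxide oxygen attacking the other at the wrong carbon), through hydride‑shift rearrangement of a trisubstituted epoxide, or through slow participation of the ester carbonyl. The fallback sets out from 6 and returns at 9, and so at 10; it closes the two rings one at a time, each facing a single epoxide. Acetylation (Ac2O, pyridine) gives tert‑butyl (4E,8E)‑10‑(acetyloxy)‑4,8‑dimethyldeca‑4,8‑dienoate F1, whose allylic acetate deactivates the neighbouring alkene. Shi epoxidation under the conditions of step 7 then touches only the remote alkene and gives tert‑butyl 3‑[(2R,3R)‑3‑[(3E)‑5‑(acetyloxy)‑3‑methylpent‑3‑en‑1‑yl]‑2‑methyloxiran‑2‑yl]propanoate F2. CSA in CH2Cl2 closes the lactone alone, with loss of 2‑methylpropene, to give (2E,6R)‑6‑hydroxy‑3‑methyl‑6‑[(2S)‑2‑methyl‑5‑oxooxolan‑2‑yl]hex‑2‑en‑1‑yl acetate F3. K2CO3 in MeOH removes the acetate to give (5S)‑5‑[(1R,4E)‑1,6‑dihydroxy‑4‑methylhex‑4‑en‑1‑yl]‑5‑methyloxolan‑2‑one F4. Sharpless epoxidation with L‑(+)‑diethyl tartrate then gives epoxy alcohol 9, which CSA cyclises to 10.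

2. Step 15. The coupling may suffer from protodeboronation of the hindered alkenylboronate, base‑induced opening or γ‑deprotonation of the butenolide, or loss of alkene geometry and branched coupling through isomerisation of the allylpalladium intermediate. The fallback sets out from 11 and returns at 21; it replaces the basic boron coupling by a neutral tin coupling. Takai‑type stannyl olefination (CrCl2, Bu3SnCHBr2, LiI, THF/DMF) gives (5S)‑5‑methyl‑5‑{(2R,5R)‑5‑methyl‑5‑[(E)‑2‑(tributylstannyl)ethenyl]oxolan‑2‑yl}oxolan‑2‑one F5, and base‑free Stille coupling with 20 (Pd2(dba)3, AsPh3, THF, rt to 50 °C) gives 21.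

3. Step 12. The sp3–sp2 coupling may be eroded by β‑hydride elimination or reduction at the alkylpalladium stage, or by decomposition of the bromobutenolide. The fallback sets out from 16 and returns at 18; it builds the butenolide alkene by sulfoxide elimination instead of cross‑coupling. Alkylation of the potassium enolate of commercial 3‑(phenylsulfanyl)oxolan‑2‑one with 16 (KN(SiMe3)2, THF/DMPU, NaI) gives 3‑(4‑methylpent‑3‑en‑1‑yl)‑3‑(phenylsulfanyl)oxolan‑2‑one F6. NaIO4 in MeOH/H2O oxidises the sulfide, without touching the alkene, to 3‑(benzenesulfinyl)‑3‑(4‑methylpent‑3‑en‑1‑yl)oxolan‑2‑one F7. Thermal syn‑elimination toward the ring hydrogen (toluene, 110 °C, CaCO3) gives 18.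

**Further compounds**
F1 | step 8 | tert‑butyl (4E,8E)‑10‑(acetyloxy)‑4,8‑dimethyldeca‑4,8‑dienoate | CC(C)(C)OC(=O)CC/C(C)=C/CC/C(C)=C/COC(C)=O
F2 | step 8 | tert‑butyl 3‑[(2R,3R)‑3‑[(3E)‑5‑(acetyloxy)‑3‑methylpent‑3‑en‑1‑yl]‑2‑methyloxiran‑2‑yl]propanoate | CC(=O)OC/C=C(\C)CC[C@H]1O[C@]1(C)CCC(=O)OC(C)(C)C
F3 | step 8 | (2E,6R)‑6‑hydroxy‑3‑methyl‑6‑[(2S)‑2‑methyl‑5‑oxooxolan‑2‑yl]hex‑2‑en‑1‑yl acetate | CC(=O)OC/C=C(\C)CC[C@@H](O)[C@]1(C)CCC(=O)O1
F4 | step 8 | (5S)‑5‑[(1R,4E)‑1,6‑dihydroxy‑4‑methylhex‑4‑en‑1‑yl]‑5‑methyloxolan‑2‑one | OC/C=C(\C)CC[C@@H](O)[C@]1(C)CCC(=O)O1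
F5 | step 15 | (5S)‑5‑methyl‑5‑{(2R,5R)‑5‑methyl‑5‑[(E)‑2‑(tributylstannyl)ethenyl]oxolan‑2‑yl}oxolan‑2‑one | CCCC[Sn](CCCC)(CCCC)/C=C/[C@@]1(C)CC[C@H]([C@]2(C)CCC(=O)O2)O1
F6 | step 12 | 3‑(4‑methylpent‑3‑en‑1‑yl)‑3‑(phenylsulfanyl)oxolan‑2‑one (racemic) | CC(C)=CCCC1(CCOC1=O)Sc1ccccc1
F7 | step 12 | 3‑(benzenesulfinyl)‑3‑(4‑methylpent‑3‑en‑1‑yl)oxolan‑2‑one (diastereomer mixture) | CC(C)=CCCC1(CCOC1=O)S(=O)c1ccccc1
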